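**Strategy**

The flavanone is disconnected at the C2–C3 bond of ring C. C2 is a benzylic CH bonded to O1 and to ring B, so it can be carried as the CH2 of a ring B benzyl ether on O1. A chiral dirhodium carbene generated at C3 from a ring A diazomethyl ketone inserts into one of these two C–H bonds; this single operation forms C2–C3, closes ring C and sets (2S)-C2. The precursor is a pentasubstituted ring A whose diazoacetyl group sits between a triisopropylsilyl ether and the O1 benzyl ether, with the limonene-derived C8 side chain (tertiary alcohol as triethylsilyl ether) attached beforehand by Negishi coupling.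

Key step: step 14

Remark on the chemistry: Rh2(PTTL)4, dirhodium tetrakis[N-phthaloyl-tert-leucinate] of divalent rhodium, is used as the enantiomer that a test shows to give the (2S) product.
Remark on the chemistry: epoxide 2 is carried as its cis/trans mixture because both isomers give 3; flavanone numbering (O1, C2, C3, C4, C5 to C8, ring B primed) is used for the late compounds.

**Route**

Step 1
Reactants: 1 (R)-limonene
Product: 2 (4R)-limonene 1,2-oxide (cis/trans mixture at C1/C2)
Conditions: mCPBA (1.0 equiv), NaHCO3, CH2Cl2, 0 °C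
Reagents that add atoms: mCPBA, O=C(OO)c1cccc(Cl)c1
Why: Prilezhaev epoxidation is electrophilic, so the trisubstituted ring alkene should react well ahead of the 1,1-disubstituted isopropenyl group; C4 is not touched and both epoxide diastereomers converge in step 2.

Step 2
Reactants: 2 (4R)-limonene 1,2-oxide
Product: 3 (3R)-6-oxo-3-(prop-1-en-2-yl)heptanal
Conditions: H5IO6 (1.1 equiv), THF/H2O, 0 °C → rt
Reagents that add atoms: water, O
Why: Periodic acid should hydrolyse the epoxide to the 1,2-diol in the flask and cleave it at once (Malaprade glycol cleavage), opening the terpene ring without affecting the isopropenyl group or the stereocentre; crude 3 is taken on directly because it tends to undergo intramolecular aldol condensation.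

Step 3
Reactants: 3 (3R)-6-oxo-3-(prop-1-en-2-yl)heptanal
Product: 4 (3R)-6-oxo-3-(prop-1-en-2-yl)heptanoic acid
Conditions: NaClO2, NaH2PO4, 2-methyl-2-butene (excess), t-BuOH/H2O, 0 °C → rt
Reagents that add atoms: sodium chlorite, [Na+].[O-]Cl=O
Why: Pinnick oxidation converts the aldehyde into the acid under buffered, non-enolising conditions, with excess 2-methyl-2-butene trapping HOCl so that the isopropenyl group and the ketone are left alone.

Step 4
Reactants: 4 (3R)-6-oxo-3-(prop-1-en-2-yl)heptanoic acid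
Product: 5 (3R)-6-hydroxy-6-methyl-3-(prop-1-en-2-yl)heptanoic acid
Conditions: MeMgBr (3.5 equiv), THF, −40 → 0 °C; aq. NH4Cl, then citric acid to pH 4
Reagents that add atoms: methylmagnesium bromide, C[Mg]Br
Why: Grignard addition: the first equivalent forms the magnesium carboxylate, which is inert at this temperature, and further reagent adds to the methyl ketone to give the dimethyl carbinol; lactonisation would need a seven-membered ring and is not expected.

Step 5
Reactants: 5 (3R)-6-hydroxy-6-methyl-3-(prop-1-en-2-yl)heptanoic acid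
Product: 7 (3R)-6-methyl-3-(prop-1-en-2-yl)-6-(triethylsilyloxy)heptanoic acid, via triethylsilyl ester 6 (not isolated)
Conditions: TESOTf (2.4 equiv), 2,6-lutidine, CH2Cl2, −78 → 0 °C; then K2CO3, THF/H2O, 0 °C; acidify to pH 5
Reagents that add atoms: triethylsilyl triflate, CC[Si](CC)(CC)OS(=O)(=O)C(F)(F)F
Why: A silyl triflate with a hindered pyridine base silylates even a tertiary alcohol, and the silyl ester formed alongside is far more labile than the tertiary silyl ether, so mild aqueous carbonate should hydrolyse it selectively.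

Step 6
Reactants: 7 (3R)-6-methyl-3-(prop-1-en-2-yl)-6-(triethylsilyloxy)heptanoic acid
Product: 9 triethyl{[(5S)-6-iodo-2-methyl-5-(prop-1-en-2-yl)hexan-2-yl]oxy}silane, via Barton ester 8 (not isolated)
Conditions: 1-hydroxypyridine-2(1H)-thione, DCC, DMAP (cat.), CH2Cl2, 0 °C → rt, dark; then CHI3 (2.5 equiv), tungsten lamp, rt
Reagents that add atoms: iodoform, IC(I)I
Why: Barton decarboxylative iodination: the thiohydroxamate ester fragments under visible light in a radical chain to CO2 and a primary alkyl radical, which should abstract iodine from iodoform much faster than it adds to the neighbouring isopropenyl group; this excises the former aldehyde carbon and leaves the stereocentre untouched (the descriptor becomes S only because CH2I outranks isopropenyl).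

Step 7
Reactants: 10 4-hydroxy-2-methoxybenzaldehyde
Product: 11 2-methoxy-4-(triisopropylsilyloxy)benzaldehyde
Conditions: TIPSCl (1.2 equiv), imidazole (2.5 equiv), DMF, rt
Reagents that add atoms: triisopropylsilyl chloride, CC(C)[Si](Cl)(C(C)C)C(C)C
Why: Standard silylation of a phenol; the triisopropylsilyl group is chosen because it has no C–H bond alpha to oxygen and should survive the later base, zinc and carbene steps.

Step 8
Reactants: 11 2-methoxy-4-(triisopropylsilyloxy)benzaldehyde
Product: 12 [2-methoxy-4-(triisopropylsilyloxy)phenyl]methanol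
Conditions: NaBH4, THF/EtOH, 0 °C
Reagents that add atoms: none
Why: Borohydride reduction of an aryl aldehyde to the benzyl alcohol at low temperature should leave the aryl silyl ether intact.

Step 9
Reactants: 13 2,4,6-trihydroxyacetophenone (phloracetophenone, dried)
Product: 14 1-[2-hydroxy-4,6-bis(triisopropylsilyloxy)phenyl]ethan-1-one
Conditions: TIPSCl (2.2 equiv), imidazole (5 equiv), DMF, 0 °C → rt
Reagents that add atoms: triisopropylsilyl chloride, CC(C)[Si](Cl)(C(C)C)C(C)C
Why: Silylation should occur at the para hydroxyl and at one of the two equivalent ortho hydroxyls, while the last hydroxyl, chelated to the acetyl carbonyl, stays free, the usual outcome of double protection of phloracetophenone.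

Step 10
Reactants: 14 1-[2-hydroxy-4,6-bis(triisopropylsilyloxy)phenyl]ethan-1-one
Product: 15 1-[2-hydroxy-3-iodo-4,6-bis(triisopropylsilyloxy)phenyl]ethan-1-one
Conditions: NIS (1.05 equiv), MeCN/CH2Cl2, 0 °C → rt, dark
Reagents that add atoms: N-iodosuccinimide, O=C1CCC(=O)N1I
Why: Electrophilic aromatic iodination: of the two open ring positions, C3 lies next to the small free hydroxyl whereas C5 is buried between two triisopropylsilyloxy groups, so substitution should occur at C3, the future C8.

Step 11
Reactants: 15 1-[2-hydroxy-3-iodo-4,6-bis(triisopropylsilyloxy)phenyl]ethan-1-one; 12 [2-methoxy-4-(triisopropylsilyloxy)phenyl]methanol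
Product: 16 1-[3-iodo-2-{[2-methoxy-4-(triisopropylsilyloxy)phenyl]methoxy}-4,6-bis(triisopropylsilyloxy)phenyl]ethan-1-one
Conditions: PPh3 (1.5 equiv), DIAD (1.5 equiv), THF, 0 °C → rt
Reagents that add atoms: none
Why: Mitsunobu etherification joins the acidic chelated phenol to the primary benzylic alcohol under neutral conditions, avoiding both a labile electron-rich benzyl halide and the carbonate bases that cleave aryl silyl ethers; the O1–CH2 bond of the future ring C is thereby in place.

Step 12
Reactants: 9 triethyl{[(5S)-6-iodo-2-methyl-5-(prop-1-en-2-yl)hexan-2-yl]oxy}silane; 16 1-[3-iodo-2-{[2-methoxy-4-(triisopropylsilyloxy)phenyl]methoxy}-4,6-bis(triisopropylsilyloxy)phenyl]ethan-1-one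
Product: 18 1-[2-{[2-methoxy-4-(triisopropylsilyloxy)phenyl]methoxy}-3-[(2R)-5-methyl-2-(prop-1-en-2-yl)-5-(triethylsilyloxy)hexyl]-4,6-bis(triisopropylsilyloxy)phenyl]ethan-1-one, via alkylzinc iodide 17 (not isolated)
Conditions: 9, Zn dust (activated with BrCH2CH2Br, Me3SiCl), LiCl, THF, 35 °C; then 16, Pd(OAc)2 (5 mol%), SPhos (10 mol%), THF/NMP, 50 °C
Reagents that add atoms: none
Why: Negishi coupling: zinc inserts into the primary C–I bond, the alkylzinc iodide tolerates ketone, silyl ether and alkene, and a bulky biarylphosphine catalyst of zerovalent palladium formed in the flask should couple it at the doubly ortho-flanked aryl iodide faster than beta-hydride elimination; benzylation precedes this step so that no phenolic proton consumes the zinc reagent, and the stereocentre beta to zinc is not affected.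

Step 13
Reactants: 18 1-[2-{[2-methoxy-4-(triisopropylsilyloxy)phenyl]methoxy}-3-[(2R)-5-methyl-2-(prop-1-en-2-yl)-5-(triethylsilyloxy)hexyl]-4,6-bis(triisopropylsilyloxy)phenyl]ethan-1-one
Product: 20 2-diazo-1-[2-{[2-methoxy-4-(triisopropylsilyloxy)phenyl]methoxy}-3-[(2R)-5-methyl-2-(prop-1-en-2-yl)-5-(triethylsilyloxy)hexyl]-4,6-bis(triisopropylsilyloxy)phenyl]ethan-1-one, via trifluoroacetyl ketone 19 (not isolated)
Conditions: LiN(SiMe3)2 (1.2 equiv), THF, −78 °C; CF3CO2CH2CF3 (1.4 equiv), −78 °C; aq. NH4Cl; then p-ABSA (1.5 equiv), Et3N (1.5 equiv), H2O (1 equiv), MeCN, rt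
Reagents that add atoms: 4-acetamidobenzenesulfonyl azide, CC(=O)Nc1ccc(S(=O)(=O)N=[N+]=[N-])cc1
Why: Detrifluoroacetylative diazo transfer: the kinetic lithium enolate of the methyl ketone is acylated by trifluoroethyl trifluoroacetate (Claisen condensation), the activated 1,3-diketone accepts the diazo group from the sulfonyl azide (Regitz-type transfer), and the trifluoroacetyl group, never part of the isolated product, leaves on the sulfonamide nitrogen; at −78 °C the ortho silyloxy group should not migrate to the enolate.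

Step 14
Reactants: 20 2-diazo-1-[2-{[2-methoxy-4-(triisopropylsilyloxy)phenyl]methoxy}-3-[(2R)-5-methyl-2-(prop-1-en-2-yl)-5-(triethylsilyloxy)hexyl]-4,6-bis(triisopropylsilyloxy)phenyl]ethan-1-one
Product: 21 (2S)-2-[2-methoxy-4-(triisopropylsilyloxy)phenyl]-8-[(2R)-5-methyl-2-(prop-1-en-2-yl)-5-(triethylsilyloxy)hexyl]-5,7-bis(triisopropylsilyloxy)-2,3-dihydro-4H-chromen-4-one
Conditions: Rh2(PTTL)4 (2 mol%, enantiomer chosen for the C2 configuration of 21), dry CH2Cl2, slow addition of 20 over 2 h, −20 → 0 °C
Reagents that add atoms: none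
Why: The catalyst expels N2 from 20 to give an electrophilic rhodium carbene at C3, which takes up a benzylic C–H bond of the O1–CH2–aryl group through a concerted, asynchronous three-centre transition state with hydride-transfer character and so forms the C2–C3 bond. The closest known reaction type is the dirhodium-carboxylate-catalysed intramolecular C–H insertion of ortho-alkoxyaryl diazomethyl ketones at the carbon next to the ether oxygen, which gives 2-substituted chroman-4-ones. Ring C closes as a six-membered ring by 1,6-insertion (C3 as atom 1, then C4, C4a, C8a, O1 and C2 as atom 6), and no other C–H bond can be reached through a five- or six-membered transition state. The new C2 centre is set by the chiral phthalimido-tert-leucinate ligands, which differentiate the two benzylic hydrogens; the remote (R) centre of the C8 chain is too far away to interfere. The step needs insertion to outrun attack of the carbene on O1 (oxonium ylide, then Stevens 1,2-benzyl shift to a benzofuranone), and this is favoured by the hydridic, doubly activated C–H bond (alpha to oxygen, on electron-rich ring B), by the weakly basic aryl ether oxygen flanked on both sides, and by low temperature in a non-coordinating solvent. The silyl ethers offer neither a C–H bond alpha to oxygen nor an accessible oxygen lone pair, so the C5 and C7 oxygens should not compete, and slow addition suppresses carbene dimerisation and intermolecular cyclopropanation of the isopropenyl group.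

Step 15
Reactants: 21 (2S)-2-[2-methoxy-4-(triisopropylsilyloxy)phenyl]-8-[(2R)-5-methyl-2-(prop-1-en-2-yl)-5-(triethylsilyloxy)hexyl]-5,7-bis(triisopropylsilyloxy)-2,3-dihydro-4H-chromen-4-one
Product: 22 (2S)-5,7-dihydroxy-2-(4-hydroxy-2-methoxyphenyl)-8-[(2R)-5-hydroxy-5-methyl-2-(prop-1-en-2-yl)hexyl]-2,3-dihydro-4H-chromen-4-one (target)
Conditions: Bu4NF/AcOH (1:1, 8 equiv), THF, 0 °C → rt
Reagents that add atoms: none
Why: Fluoride cleaves all four Si–O bonds, and buffering with acetic acid keeps the liberated phenols protonated, so base-induced opening of ring C to the chalcone (which would scramble C2 and is favoured by a free 4'-hydroxyl) is avoided, while the medium is too weakly acidic to add the tertiary alcohol or the C7 hydroxyl to the isopropenyl group.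

**Compound list**

1 | (R)-limonene | C=C(C)[C@@H]1CCC(C)=CC1 | starting material
2 | (4R)-limonene 1,2-oxide (cis/trans mixture) | C=C(C)[C@@H]1CCC2(C)OC2C1 | intermediate
3 | (3R)-6-oxo-3-(prop-1-en-2-yl)heptanal | C=C(C)[C@@H](CC=O)CCC(C)=O | intermediate
4 | (3R)-6-oxo-3-(prop-1-en-2-yl)heptanoic acid | C=C(C)[C@@H](CC(=O)O)CCC(C)=O | intermediate
5 | (3R)-6-hydroxy-6-methyl-3-(prop-1-en-2-yl)heptanoic acid | C=C(C)[C@@H](CC(=O)O)CCC(C)(C)O | intermediate
6 | triethylsilyl (3R)-6-methyl-3-(prop-1-en-2-yl)-6-(triethylsilyloxy)heptanoate (not isolated) | C=C(C)[C@@H](CC(=O)O[Si](CC)(CC)CC)CCC(C)(C)O[Si](CC)(CC)CC | intermediate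
7 | (3R)-6-methyl-3-(prop-1-en-2-yl)-6-(triethylsilyloxy)heptanoic acid | C=C(C)[C@@H](CC(=O)O)CCC(C)(C)O[Si](CC)(CC)CC | intermediate
8 | 2-thioxopyridin-1(2H)-yl (3R)-6-methyl-3-(prop-1-en-2-yl)-6-(triethylsilyloxy)heptanoate (Barton ester, not isolated) | C=C(C)[C@@H](CC(=O)On1ccccc1=S)CCC(C)(C)O[Si](CC)(CC)CC | intermediate
9 | triethyl{[(5S)-6-iodo-2-methyl-5-(prop-1-en-2-yl)hexan-2-yl]oxy}silane | C=C(C)[C@@H](CI)CCC(C)(C)O[Si](CC)(CC)CC | intermediate
10 | 4-hydroxy-2-methoxybenzaldehyde | COc1cc(O)ccc1C=O | starting material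
11 | 2-methoxy-4-(triisopropylsilyloxy)benzaldehyde | COc1cc(O[Si](C(C)C)(C(C)C)C(C)C)ccc1C=O | intermediate
12 | [2-methoxy-4-(triisopropylsilyloxy)phenyl]methanol | COc1cc(O[Si](C(C)C)(C(C)C)C(C)C)ccc1CO | intermediate
13 | 2,4,6-trihydroxyacetophenone | CC(=O)c1c(O)cc(O)cc1O | starting material
14 | 1-[2-hydroxy-4,6-bis(triisopropylsilyloxy)phenyl]ethan-1-one | CC(=O)c1c(O)cc(O[Si](C(C)C)(C(C)C)C(C)C)cc1O[Si](C(C)C)(C(C)C)C(C)C | intermediate
15 | 1-[2-hydroxy-3-iodo-4,6-bis(triisopropylsilyloxy)phenyl]ethan-1-one | CC(=O)c1c(O)c(I)c(O[Si](C(C)C)(C(C)C)C(C)C)cc1O[Si](C(C)C)(C(C)C)C(C)C | intermediate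
16 | 1-[3-iodo-2-{[2-methoxy-4-(triisopropylsilyloxy)phenyl]methoxy}-4,6-bis(triisopropylsilyloxy)phenyl]ethan-1-one | CC(=O)c1c(OCc2ccc(O[Si](C(C)C)(C(C)C)C(C)C)cc2OC)c(I)c(O[Si](C(C)C)(C(C)C)C(C)C)cc1O[Si](C(C)C)(C(C)C)C(C)C | intermediate
17 | [(2S)-5-methyl-2-(prop-1-en-2-yl)-5-(triethylsilyloxy)hexyl]zinc iodide (not isolated) | C=C(C)[C@@H](C[Zn]I)CCC(C)(C)O[Si](CC)(CC)CC | intermediate
18 | 1-[2-{[2-methoxy-4-(triisopropylsilyloxy)phenyl]methoxy}-3-[(2R)-5-methyl-2-(prop-1-en-2-yl)-5-(triethylsilyloxy)hexyl]-4,6-bis(triisopropylsilyloxy)phenyl]ethan-1-one | C=C(C)[C@H](CCC(C)(C)O[Si](CC)(CC)CC)Cc1c(O[Si](C(C)C)(C(C)C)C(C)C)cc(O[Si](C(C)C)(C(C)C)C(C)C)c(C(C)=O)c1OCc1ccc(O[Si](C(C)C)(C(C)C)C(C)C)cc1OC | intermediate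
19 | 4,4,4-trifluoro-1-[2-{[2-methoxy-4-(triisopropylsilyloxy)phenyl]methoxy}-3-[(2R)-5-methyl-2-(prop-1-en-2-yl)-5-(triethylsilyloxy)hexyl]-4,6-bis(triisopropylsilyloxy)phenyl]butane-1,3-dione (not isolated) | C=C(C)[C@H](CCC(C)(C)O[Si](CC)(CC)CC)Cc1c(O[Si](C(C)C)(C(C)C)C(C)C)cc(O[Si](C(C)C)(C(C)C)C(C)C)c(C(=O)CC(=O)C(F)(F)F)c1OCc1ccc(O[Si](C(C)C)(C(C)C)C(C)C)cc1OC | intermediate
20 | 2-diazo-1-[2-{[2-methoxy-4-(triisopropylsilyloxy)phenyl]methoxy}-3-[(2R)-5-methyl-2-(prop-1-en-2-yl)-5-(triethylsilyloxy)hexyl]-4,6-bis(triisopropylsilyloxy)phenyl]ethan-1-one | C=C(C)[C@H](CCC(C)(C)O[Si](CC)(CC)CC)Cc1c(O[Si](C(C)C)(C(C)C)C(C)C)cc(O[Si](C(C)C)(C(C)C)C(C)C)c(C(=O)C=[N+]=[N-])c1OCc1ccc(O[Si](C(C)C)(C(C)C)C(C)C)cc1OC | intermediate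
21 | (2S)-2-[2-methoxy-4-(triisopropylsilyloxy)phenyl]-8-[(2R)-5-methyl-2-(prop-1-en-2-yl)-5-(triethylsilyloxy)hexyl]-5,7-bis(triisopropylsilyloxy)-2,3-dihydro-4H-chromen-4-one | C=C(C)[C@H](CCC(C)(C)O[Si](CC)(CC)CC)Cc1c(O[Si](C(C)C)(C(C)C)C(C)C)cc(O[Si](C(C)C)(C(C)C)C(C)C)c2c1O[C@H](c1ccc(O[Si](C(C)C)(C(C)C)C(C)C)cc1OC)CC2=O | intermediate
22 | (2S)-5,7-dihydroxy-2-(4-hydroxy-2-methoxyphenyl)-8-[(2R)-5-hydroxy-5-methyl-2-(prop-1-en-2-yl)hexyl]-2,3-dihydro-4H-chromen-4-one | C=C(C)[C@H](CCC(C)(C)O)Cc1c(O)cc(O)c2c1O[C@H](c1ccc(O)cc1OC)CC2=O | target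

**Step count and risks**

Total step count: 15. Longest linear sequence: 10 steps (steps 1 to 6, then 12 to 15).

Steps most likely to fail:

Step 14. The carbene may be intercepted by the O1 lone pair (oxonium ylide, then 1,2-benzyl shift) before it inserts, or the catalyst may not distinguish the two benzylic hydrogens well enough. The fallback closes ring C first and adds ring B by asymmetric conjugate addition. It sets out from 18: oxidative removal of the electron-rich benzyl group (DDQ, CH2Cl2/pH 7 buffer, 0 °C) should give the 2-hydroxyaryl methyl ketone F1 and return aldehyde 11. Heating F1 with N,N-dimethylformamide dimethyl acetal (toluene, 90 °C) should give the enaminone F2, which should close to the 8-alkyl-5,7-bis(silyloxy)chromone F3 with PPTS in CH2Cl2. In parallel, commercial 4-bromo-3-methoxyphenol is silylated (TIPSCl, imidazole, DMF) to the aryl bromide F4 and converted by Miyaura borylation (B2pin2, PdCl2(dppf), KOAc, dioxane, 80 °C) into the aryl pinacol boronate F5. Rhodium-catalysed asymmetric 1,4-addition of F5 to F3 ([Rh(OH)(cod)]2 of monovalent rhodium with a chiral MeO-BIPHEP-type bisphosphine, dioxane/H2O, K3PO4, 40 °C) is a known enantioselective entry to flavanones from chromones. It should set C2 under ligand control and return to the route at 21.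

Step 12. Oxidative addition and transmetalation at the doubly ortho-flanked C–I bond may be slow, so that beta-hydride elimination or protonolysis of the alkylzinc takes over, or zinc insertion may be accompanied by homocoupling. The fallback changes the metal to boron (B-alkyl Suzuki–Miyaura coupling). It sets out from 9: iodine–lithium exchange (t-BuLi, Et2O, −78 °C) should give the alkyllithium F6, which is trapped with B-methoxy-9-BBN to give the lithium B-alkyl-B-methoxy borinate F7. Coupling of F7 with 16 (PdCl2(dppf) of divalent palladium as precatalyst, K3PO4, DMF/THF, rt) should return to the route at 18.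

Step 11. The chelated, doubly flanked phenol may react sluggishly, allowing the activated electron-rich benzyl alcohol to decompose by self-alkylation. The fallback is a Williamson etherification with a preformed halide. It sets out from 12: Appel-type chlorination (PPh3, N-chlorosuccinimide, THF, 0 °C) should give the benzyl chloride F8, used at once. Alkylation of 15 with F8 (NaH, Bu4NI cat., THF/DMF, 0 °C → rt) should return to the route at 16.

**Further compounds**

F1 | step 14 | 1-{2-hydroxy-3-[(2R)-5-methyl-2-(prop-1-en-2-yl)-5-(triethylsilyloxy)hexyl]-4,6-bis(triisopropylsilyloxy)phenyl}ethan-1-one | C=C(C)[C@H](CCC(C)(C)O[Si](CC)(CC)CC)Cc1c(O[Si](C(C)C)(C(C)C)C(C)C)cc(O[Si](C(C)C)(C(C)C)C(C)C)c(C(C)=O)c1O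
F2 | step 14 | (2E)-3-(dimethylamino)-1-{2-hydroxy-3-[(2R)-5-methyl-2-(prop-1-en-2-yl)-5-(triethylsilyloxy)hexyl]-4,6-bis(triisopropylsilyloxy)phenyl}prop-2-en-1-one | C=C(C)[C@H](CCC(C)(C)O[Si](CC)(CC)CC)Cc1c(O[Si](C(C)C)(C(C)C)C(C)C)cc(O[Si](C(C)C)(C(C)C)C(C)C)c(C(=O)/C=C/N(C)C)c1O
F3 | step 14 | 8-[(2R)-5-methyl-2-(prop-1-en-2-yl)-5-(triethylsilyloxy)hexyl]-5,7-bis(triisopropylsilyloxy)-4H-chromen-4-one | C=C(C)[C@H](CCC(C)(C)O[Si](CC)(CC)CC)Cc1c(O[Si](C(C)C)(C(C)C)C(C)C)cc(O[Si](C(C)C)(C(C)C)C(C)C)c2c1OC=CC2=O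
F4 | step 14 | (4-bromo-3-methoxyphenoxy)tri(propan-2-yl)silane | COc1cc(O[Si](C(C)C)(C(C)C)C(C)C)ccc1Br
F5 | step 14 | [3-methoxy-4-(4,4,5,5-tetramethyl-1,3,2-dioxaborolan-2-yl)phenoxy]tri(propan-2-yl)silane | COc1cc(O[Si](C(C)C)(C(C)C)C(C)C)ccc1B1OC(C)(C)C(C)(C)O1
F6 | step 12 | [(2S)-5-methyl-2-(prop-1-en-2-yl)-5-(triethylsilyloxy)hexyl]lithium | C=C(C)[C@@H](C[Li])CCC(C)(C)O[Si](CC)(CC)CC
F7 | step 12 | lithium 9-methoxy-9-[(2S)-5-methyl-2-(prop-1-en-2-yl)-5-(triethylsilyloxy)hexyl]-9-boranuidabicyclo[3.3.1]nonane | [Li+].C=C(C)[C@@H](C[B-]1(OC)C2CCCC1CCC2)CCC(C)(C)O[Si](CC)(CC)CC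
F8 | step 11 | [4-(chloromethyl)-3-methoxyphenoxy]tri(propan-2-yl)silane | COc1cc(O[Si](C(C)C)(C(C)C)C(C)C)ccc1CCl
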